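A direct plan would start from the catechol ester A1, methyl 3-(3,4-dihydroxyphenyl)propanoate, and convert it in three steps (diphenylmethylene ketal, LiAlH4 reduction, Mitsunobu esterification) into the 2,4,6-triisopropylbenzoate A2.
It would lithiate A2 with s-BuLi/(−)-sparteine, add it twice to the linchpin A3, bis(pinacolboryl)methane, in a one-pot double lithiation–borylation, and oxidise to the ketal-protected (3R,5R)-diol A4; orthoester mono-acetylation and hydrogenolysis would finish.
Weak point 1, the double lithiation–borylation–oxidation: a four-component cryogenic one-pot step that would consume 2.5 equiv of a three-step ester and of sparteine, would have to homologate the primary boronate in preference to the secondary one, and would expose the acidic CH2 of A3 to a strong base.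
Weak point 2, the setting of C3 and C5: each centre would be set separately by a stoichiometric chiral diamine, so every mismatched pair would end as the meso diastereomer, which has to be separated.
Weak point 3, the three-step run-up from A1 to A2: ketalisation at 170 °C, ester reduction and re-esterification would form no skeletal bond, and the triisopropylbenzoate would be discarded as a leaving group.

**Retrosynthetic overview**
The target is read as the mono-acetate of a C2-symmetric anti-1,3-diol: C3 (OAc) and C5 (OH) flank the C4 methylene and carry identical 2-(3,4-dihydroxyphenyl)ethyl arms, so C3 and C5 are the two carbonyl carbons of a tetrahydrocurcuminoid heptane-3,5-dione, the presumed biogenetic precursor.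
Key disconnection: the C3–H and C5–H bonds; one (R)-BINAP–ruthenium double hydrogenation of the achiral, mirror-symmetric diketone would set both stereocentres as a group with catalytic chirality.
The diketone would come in one operation from acetylacetone (C2–C6) and two molecules of 3,4-bis(benzyloxy)benzyl chloride (C1 and C7) by two-directional terminal alkylation, which forms C1–C2 and C6–C7; C3–C4 and C4–C5 are bought.
No ring is formed: both benzene rings are purchased with the catechol oxygens masked as benzyl ethers, which are removed last, after an orthoester mono-acetylation that is degenerate in the C2-symmetric diol.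
The design needs no stoichiometric chiral reagent, no cryogenic organolithium linchpin, no leaving-group auxiliary and no run-up steps: four steps in all.

Key step: step 2

Remark: 3,4-bis(benzyloxy)benzyl chloride is taken as a commercial reagent; because the diol core is C2-symmetric, acetylation of either hydroxyl (and any later 1,3-acyl shift) gives the same (3R,5R) mono-acetate.

Step 1
Reactants: 1 3,4-bis(benzyloxy)benzyl chloride (2.0 equiv); 2 acetylacetone (pentane-2,4-dione, 1.0 equiv)
Product: 5 1,7-bis[3,4-bis(benzyloxy)phenyl]heptane-3,5-dione, via acetylacetone dianion 3 (not isolated), via monobenzylated diketone 4 (not isolated)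
Conditions: LiN(i-Pr)2 (2.0 equiv), THF, 0 °C; 1 (1.0 equiv), 0 °C → rt; LiN(i-Pr)2 (1.0 equiv), 0 °C; 1 (1.0 equiv), 0 °C → rt; 1 M HCl work-up
Reagents that add atoms: none
Why: Terminal (γ) alkylation of a β-diketone dianion: the terminal carbanion of 3 is its most nucleophilic site and displaces the benzylic chloride to form C1–C2, and a third equivalent of base then ionises the remaining methyl group of 4 (methyl in preference to methylene) so that the second benzylation forms C6–C7; no stereocentre is involved.

Step 2
Reactants: 5 1,7-bis[3,4-bis(benzyloxy)phenyl]heptane-3,5-dione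
Product: 7 (3R,5R)-1,7-bis[3,4-bis(benzyloxy)phenyl]heptane-3,5-diol, via hydroxy ketone 6 (not isolated)
Conditions: H2 (80 atm), RuCl2[(R)-BINAP] (1 mol%), MeOH/CH2Cl2 (3:1), 50 °C, 48 h
Reagents that add atoms: none
Why: Noyori asymmetric hydrogenation of a β-diketone: the ruthenium monohydride formed from RuCl2[(R)-BINAP] and H2 binds the keto form of 5 through both oxygens and delivers hydride to the carbonyl face left open by the (R)-BINAP ligand, giving hydroxy ketone 6, which rebinds as a hydroxyl–carbonyl chelate and is reduced again under control of the same ligand. The closest known cases are pentane-2,4-dione and its 1,5-disubstituted analogues, which give anti-1,3-diols with this catalyst; (R)-BINAP is chosen because it gives the (R,R)-diol there, and the 2-arylethyl arm only takes the place of methyl as the lowest-ranked carbon substituent. No ring is closed. Both new stereocentres (C3 and C5) are set by the ligand, and because the two reductions are controlled independently the minor enantiomer of 6 should end mainly as the meso diol, removable by crystallisation or chromatography, so the anti diol should be enantiomerically purer than a single reduction would make it. The step needs anti over syn selectivity, secured by matched catalyst control in the second reduction, and chemoselectivity for C=O over the four benzyl ethers, secured by the homogeneous divalent ruthenium catalyst, which does not cleave benzyl ethers.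

Step 3
Reactants: 7 (3R,5R)-1,7-bis[3,4-bis(benzyloxy)phenyl]heptane-3,5-diol
Product: 9 (3R,5R)-1,7-bis[3,4-bis(benzyloxy)phenyl]-5-hydroxyheptan-3-yl acetate, via cyclic orthoester 8 (not isolated)
Conditions: MeC(OMe)3 (1.5 equiv), PPTS (5 mol%), CH2Cl2, rt, 1 h; then H2O, rt, 30 min
Reagents that add atoms: trimethyl orthoacetate, CC(OC)(OC)OC; water, O
Why: Orthoester mono-acylation: acid-catalysed orthoester exchange closes the 2-methoxy-2-methyl-1,3-dioxane 8, whose hydrolysis through the dioxan-2-ylium ion can release only one acetate and one free hydroxyl; since 7 is C2-symmetric both modes of ring opening give the same compound, and no C–O bond at C3 or C5 is broken.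

Step 4
Reactants: 9 (3R,5R)-1,7-bis[3,4-bis(benzyloxy)phenyl]-5-hydroxyheptan-3-yl acetate
Product: 10 (3R,5R)-1,7-bis(3,4-dihydroxyphenyl)-5-hydroxyheptan-3-yl acetate (CNP0132541.1)
Conditions: H2 (1 atm), 10% Pd/C, THF/EtOAc, rt; filtration and concentration under argon
Reagents that add atoms: none
Why: Catalytic hydrogenolysis (O-debenzylation) of the four benzylic C–O bonds under neutral conditions should free both catechols and leave the secondary acetate, the secondary alcohol and both stereocentres untouched, with the oxygen-sensitive catechols kept under inert gas.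

**Compound list**
1 | 3,4-bis(benzyloxy)benzyl chloride | ClCc1ccc(OCc2ccccc2)c(OCc2ccccc2)c1 | starting material
2 | acetylacetone (pentane-2,4-dione) | CC(=O)CC(C)=O | starting material
3 | dilithium salt of the pentane-2,4-dione 1,3-dianion | [Li+].[Li+].[CH2-]C(=O)[CH-]C(C)=O | intermediate
4 | 6-[3,4-bis(benzyloxy)phenyl]hexane-2,4-dione (present as its lithium enolate) | CC(=O)CC(=O)CCc1ccc(OCc2ccccc2)c(OCc2ccccc2)c1 | intermediate
5 | 1,7-bis[3,4-bis(benzyloxy)phenyl]heptane-3,5-dione | O=C(CCc1ccc(OCc2ccccc2)c(OCc2ccccc2)c1)CC(=O)CCc1ccc(OCc2ccccc2)c(OCc2ccccc2)c1 | intermediate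
6 | (5R)-1,7-bis[3,4-bis(benzyloxy)phenyl]-5-hydroxyheptan-3-one | O[C@H](CCc1ccc(OCc2ccccc2)c(OCc2ccccc2)c1)CC(=O)CCc1ccc(OCc2ccccc2)c(OCc2ccccc2)c1 | intermediate
7 | (3R,5R)-1,7-bis[3,4-bis(benzyloxy)phenyl]heptane-3,5-diol | O[C@H](CCc1ccc(OCc2ccccc2)c(OCc2ccccc2)c1)C[C@H](O)CCc1ccc(OCc2ccccc2)c(OCc2ccccc2)c1 | intermediate
8 | (4R,6R)-4,6-bis{2-[3,4-bis(benzyloxy)phenyl]ethyl}-2-methoxy-2-methyl-1,3-dioxane | COC1(C)O[C@H](CCc2ccc(OCc3ccccc3)c(OCc3ccccc3)c2)C[C@@H](CCc2ccc(OCc3ccccc3)c(OCc3ccccc3)c2)O1 | intermediate
9 | (3R,5R)-1,7-bis[3,4-bis(benzyloxy)phenyl]-5-hydroxyheptan-3-yl acetate | CC(=O)O[C@H](CCc1ccc(OCc2ccccc2)c(OCc2ccccc2)c1)C[C@H](O)CCc1ccc(OCc2ccccc2)c(OCc2ccccc2)c1 | intermediate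
10 | (3R,5R)-1,7-bis(3,4-dihydroxyphenyl)-5-hydroxyheptan-3-yl acetate | CC(=O)O[C@H](CCc1ccc(O)c(O)c1)C[C@H](O)CCc1ccc(O)c(O)c1 | target

**Summary**
Total step count: 4. Longest linear sequence: 4.

Steps most likely to fail:

Step 1. The one-pot double alkylation may lose regiocontrol: proton exchange between the dianion and the first product, alkylation at the central C4, or an incomplete second ionisation would give mixtures of mono-, di- and branched products. The fallback sets out from acetylacetone 2 and returns at diketone 5. Compound 2 would be pre-complexed with B2O3 (EtOAc, 70 °C), which blocks C4, and condensed at both methyl groups with 3,4-bis(benzyloxy)benzaldehyde F1 (B(OBu)3, n-BuNH2; dilute HCl work-up) in the classical boron-templated double aldol condensation. This would give the curcumin-type (1E,6E)-1,7-bis[3,4-bis(benzyloxy)phenyl]hepta-1,6-diene-3,5-dione F2. Its two styryl double bonds would then be saturated with H2 over Pd/C poisoned with diphenyl sulfide, which spares benzyl ethers, to give 5.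

Step 2. Turnover may stall at the hydroxy ketone stage because the poorly soluble diketone binds ruthenium strongly as a diketonate, and slow second reduction may erode the anti selectivity. The fallback sets out from chloride 1 and returns at diol 7. Compound 1 would be converted with Mg turnings in THF into [3,4-bis(benzyloxy)benzyl]magnesium chloride F3. With CuI (10 mol%), F3 would open both terminal epoxide carbons of the known (2S,4S)-1,2:4,5-diepoxypentane F4 (THF, −30 °C → 0 °C) to give 7 directly, with both stereocentres supplied by the bis-epoxide.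

Step 3. Ring closure to the trans-4,6-disubstituted cyclic orthoester may remain incomplete, so that acyclic mixed orthoesters hydrolyse to diol and diacetate. The fallback sets out from diol 7 and returns at mono-acetate 9. Bu2SnO (toluene, reflux, removal of water) would give the stannylene acetal (4R,6R)-4,6-bis{2-[3,4-bis(benzyloxy)phenyl]ethyl}-2,2-dibutyl-1,3,2-dioxastanninane F5. Reaction of F5 with AcCl (1.0 equiv, CH2Cl2, 0 °C) should acylate one oxygen only, the other staying bound to tin until aqueous work-up.

**Further compounds**
F1 | step 1 | 3,4-bis(benzyloxy)benzaldehyde | O=Cc1ccc(OCc2ccccc2)c(OCc2ccccc2)c1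
F2 | step 1 | (1E,6E)-1,7-bis[3,4-bis(benzyloxy)phenyl]hepta-1,6-diene-3,5-dione | O=C(/C=C/c1ccc(OCc2ccccc2)c(OCc2ccccc2)c1)CC(=O)/C=C/c1ccc(OCc2ccccc2)c(OCc2ccccc2)c1
F3 | step 2 | [3,4-bis(benzyloxy)benzyl]magnesium chloride | Cl[Mg]Cc1ccc(OCc2ccccc2)c(OCc2ccccc2)c1
F4 | step 2 | (2S,4S)-1,2:4,5-diepoxypentane | C1O[C@H]1C[C@H]1CO1
F5 | step 3 | (4R,6R)-4,6-bis{2-[3,4-bis(benzyloxy)phenyl]ethyl}-2,2-dibutyl-1,3,2-dioxastanninane | CCCC[Sn]1(CCCC)O[C@H](CCc2ccc(OCc3ccccc3)c(OCc3ccccc3)c2)C[C@@H](CCc2ccc(OCc3ccccc3)c(OCc3ccccc3)c2)O1
A1 | direct plan | methyl 3-(3,4-dihydroxyphenyl)propanoate | COC(=O)CCc1ccc(O)c(O)c1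
A2 | direct plan | 3-(2,2-diphenyl-1,3-benzodioxol-5-yl)propyl 2,4,6-triisopropylbenzoate | CC(C)c1cc(C(C)C)c(C(=O)OCCCc2ccc3c(c2)OC(O3)(c2ccccc2)c2ccccc2)c(C(C)C)c1
A3 | direct plan | bis(4,4,5,5-tetramethyl-1,3,2-dioxaborolan-2-yl)methane | CC1(C)OB(CB2OC(C)(C)C(C)(C)O2)OC1(C)C
A4 | direct plan | (3R,5R)-1,7-bis(2,2-diphenyl-1,3-benzodioxol-5-yl)heptane-3,5-diol | O[C@H](CCc1ccc2c(c1)OC(O2)(c1ccccc1)c1ccccc1)C[C@H](O)CCc1ccc2c(c1)OC(O2)(c1ccccc1)c1ccccc1
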